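**Strategy.** The cyclohexenone ring (C1–C6) is reached from a cyclopentene by one-carbon ring expansion. The γ-hydroxy ketone array of megaphone (C1=O and the benzylic OH) is stored as a bicyclic enol ether: the carbinol oxygen is the enol ether oxygen of a 1-alkoxycyclopentene made of C1, C3, C4, C5 and C6. Chlorocarbene addition to this enol ether and electrocyclic opening of the alkoxy-chlorocyclopropane insert C2 between C1 and C3 and give, after hydrolysis, the enone and the free alcohol in one operation. The enol ether comes from a cis-butyrolactone by methylenation and ring-closing metathesis. C4 comes from a chiral triflate, and the quaternary C6 is set last by allylation.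

Key step: step 9

Assumption: the (Z)-crotylborane made from (+)-Ipc2BOMe attacks the Re face of the aryl aldehyde, and the (R,R)-configured Trost ligand gives the (S)-ether in step 4; should either sense be opposite, the antipodal reagent or ligand is used.

**Step 1**
Reactants: 1 3,4,5-trimethoxybenzaldehyde
Product: 2 (1R,2S)-2-methyl-1-(3,4,5-trimethoxyphenyl)but-3-en-1-ol
Conditions: cis-2-butene, n-BuLi, KOt-Bu, THF, −78 → −45 °C; (+)-Ipc2BOMe, −78 °C; BF3·OEt2; 1, −78 °C; then NaOH, H2O2
Reagents that add atoms: (Z)-crotyldiisopinocampheylborane, made in the flask, C/C=C\CB([C@H]1C[C@H]2C[C@@H]([C@@H]1C)C2(C)C)[C@H]1C[C@H]2C[C@@H]([C@@H]1C)C2(C)C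
Why: Brown crotylboration through a chair Zimmerman–Traxler transition state, in which the (Z)-crotyl geometry gives the syn (1R,2S) relationship of the future C7 and C8 and the isopinocampheyl groups select the Re face of the aldehyde.

**Step 2**
Reactants: 2 (1R,2S)-2-methyl-1-(3,4,5-trimethoxyphenyl)but-3-en-1-ol
Product: 3 (1R,2S)-2-methyl-1-(3,4,5-trimethoxyphenyl)butane-1,4-diol
Conditions: 9-BBN (2.5 equiv), THF, 0 °C → rt; then NaOH, H2O2
Reagents that add atoms: hydrogen peroxide, OO
Why: Anti-Markovnikov hydroboration–oxidation of the terminal alkene with the bulky 9-BBN puts the hydroxyl on the terminal carbon that becomes C1, and the two existing stereocenters are not touched.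

**Step 3**
Reactants: 3 (1R,2S)-2-methyl-1-(3,4,5-trimethoxyphenyl)butane-1,4-diol
Product: 4 (4S,5R)-4-methyl-5-(3,4,5-trimethoxyphenyl)oxolan-2-one (cis-lactone)
Conditions: TEMPO (cat), PhI(OAc)2, CH2Cl2, rt
Reagents that add atoms: none
Why: TEMPO/PhI(OAc)2 oxidative lactonization, in which the primary alcohol is oxidized selectively to the aldehyde, the benzylic hydroxyl closes the lactol and a second oxidation gives the cis γ-lactone without touching either stereocenter.

**Step 4**
Reactants: 5 rac-2-vinyloxirane (butadiene monoxide)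
Product: 6 (S)-2-methoxybut-3-en-1-ol
Conditions: MeOH, Pd2(dba)3·CHCl3 (1 mol %), (R,R)-DACH-phenyl Trost ligand (3 mol %), Et3B (1 mol %), CH2Cl2, rt
Reagents that add atoms: methanol, CO
Why: Palladium-catalysed dynamic kinetic asymmetric allylic etherification, in which the diastereomeric π-allyl palladium intermediates from the racemic epoxide interconvert and the boron-bound methoxide is delivered to the internal allyl carbon under control of the chiral ligand, which sets the stereocenter that becomes C4.

**Step 5**
Reactants: 6 (S)-2-methoxybut-3-en-1-ol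
Product: 7 (S)-2-methoxybut-3-en-1-yl trifluoromethanesulfonate
Conditions: Tf2O, 2,6-lutidine, CH2Cl2, −78 °C; used crude
Reagents that add atoms: trifluoromethanesulfonic anhydride, O=S(=O)(OS(=O)(=O)C(F)(F)F)C(F)(F)F
Why: Sulfonylation of the primary alcohol gives a triflate reactive enough for enolate alkylation despite the β-methoxy group, and the stereocenter is not involved.

**Step 6**
Reactants: 4 (4S,5R)-4-methyl-5-(3,4,5-trimethoxyphenyl)oxolan-2-one; 7 (S)-2-methoxybut-3-en-1-yl trifluoromethanesulfonate
Product: 8 (3S,4S,5R)-3-[(2R)-2-methoxybut-3-en-1-yl]-4-methyl-5-(3,4,5-trimethoxyphenyl)oxolan-2-one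
Conditions: LDA, THF, −78 °C; then 7, −78 → −40 °C
Reagents that add atoms: none
Why: SN2 alkylation of the lithium lactone enolate at the primary triflate carbon leaves the methoxy stereocenter untouched, and the new center at C3 forms trans to the neighbouring 4-methyl group by approach anti to it, which is of no consequence because this center is erased in step 10.

**Step 7**
Reactants: 8 (3S,4S,5R)-3-[(2R)-2-methoxybut-3-en-1-yl]-4-methyl-5-(3,4,5-trimethoxyphenyl)oxolan-2-one
Product: 9 (2R,3S,4S)-4-[(2R)-2-methoxybut-3-en-1-yl]-3-methyl-5-methylidene-2-(3,4,5-trimethoxyphenyl)oxolane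
Conditions: Cp2TiMe2, toluene, 70 °C, dark; filtered through basic alumina
Reagents that add atoms: dimethyltitanocene Cp2TiMe2, C[Ti](C)(C1C=CC=C1)C1C=CC=C1
Why: Petasis methylenation, in which thermally generated Cp2Ti=CH2 converts the lactone carbonyl into the exocyclic enol ether through an oxatitanacyclobutane under non-basic conditions, so the α-stereocenter and the remote alkene survive.

**Step 8**
Reactants: 9 (2R,3S,4S)-4-[(2R)-2-methoxybut-3-en-1-yl]-3-methyl-5-methylidene-2-(3,4,5-trimethoxyphenyl)oxolane
Product: 10 (2R,3S,3aS,5R)-5-methoxy-3-methyl-2-(3,4,5-trimethoxyphenyl)-3,3a,4,5-tetrahydro-2H-cyclopenta[b]furan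
Conditions: second-generation Grubbs catalyst (H2IMes)(PCy3)Cl2Ru=CHPh (5 mol %), toluene, 60 °C, N2 sparge
Reagents that add atoms: none
Why: Ring-closing metathesis of the monosubstituted alkene onto the 1,1-disubstituted enol ether expels ethylene and closes the 1-alkoxycyclopentene without forming a stereocenter, and no other alkene pairing is present.

**Step 9**
Reactants: 10 (2R,3S,3aS,5R)-5-methoxy-3-methyl-2-(3,4,5-trimethoxyphenyl)-3,3a,4,5-tetrahydro-2H-cyclopenta[b]furan
Product: 13 (4R,6S)-6-[(1R,2S)-1-hydroxy-1-(3,4,5-trimethoxyphenyl)propan-2-yl]-4-methoxycyclohex-2-en-1-one, via endo-chlorocyclopropane 11 (not isolated), via oxocarbenium chloride 12 (not isolated)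
Conditions: CH2Cl2, MeLi·LiBr, Et2O, −35 → 0 °C; then H2O, THF, NaHCO3, rt
Reagents that add atoms: dichloromethane, ClCCl; water, O
Why: MeLi deprotonates CH2Cl2 and the derived chlorocarbenoid adds in a concerted [2+1] cheletropic manner to the electron-rich enol ether double bond of 10 (future C1 and C3), closing the three-membered ring of 11; the ether oxygen then drives a disrotatory 2π-electrocyclic opening of the ring-fusion cyclopropane bond with loss of the endo chloride, which turns the five-membered carbocycle into the six-membered allyl oxocarbenium ion 12, and water adds at the oxocarbenium carbon and the hemiketal opens to the enone and the free benzylic alcohol. The closest known reaction type is the halocarbene homologation of enol ethers and silyl enol ethers of cyclic ketones to 2-cycloalkenones through alkoxy- or siloxy-halocyclopropanes. No stereocenter of the target is created here: the cyclopropane stereocenters are erased in the opening, C4 and the two side-chain centers are untouched, and C6 (which may partly epimerize) is re-set in step 10. The step needs chemoselectivity for the enol ether over the trimethoxyarene, cleavage of the internal cyclopropane bond, and a chlorine cis to the carbocycle; the first is secured by the donor oxygen, the second is inherent because a cyclopropyl halide opens the bond opposite to the carbon that bears the halide, and the third rests on the Woodward–Hoffmann–DePuy rule (only the endo chloride can give a cis-cycloalkenyl cation) together with the usual syn preference of lithium chlorocarbenoids for the more substituted side.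

**Step 10**
Reactants: 13 (4R,6S)-6-[(1R,2S)-1-hydroxy-1-(3,4,5-trimethoxyphenyl)propan-2-yl]-4-methoxycyclohex-2-en-1-one
Product: 14 megaphone, (4R,6R)-6-[(1R,2S)-1-hydroxy-1-(3,4,5-trimethoxyphenyl)propan-2-yl]-4-methoxy-6-(prop-2-en-1-yl)cyclohex-2-en-1-one
Conditions: LDA (2.5 equiv), THF, −78 °C; allyl bromide, DMPU, −78 → −30 °C
Reagents that add atoms: allyl bromide, C=CCBr
Why: Kinetic deprotonation at C6 gives the cross-conjugated lithium dienolate (beside the lithium alkoxide), and C-allylation with allyl bromide should set the quaternary C6 as R by matched substrate control, namely attack anti to the C4 methoxy group (1,3-induction) and, in the A(1,3)-minimised rotamer with the C8–H bond eclipsing the enolate, anti to the benzylic carbon, so that the allyl group ends trans and the side chain cis to the methoxy group.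

**Compound list**
1 | 3,4,5-trimethoxybenzaldehyde | COc1cc(C=O)cc(OC)c1OC | starting material
2 | (1R,2S)-2-methyl-1-(3,4,5-trimethoxyphenyl)but-3-en-1-ol | C=C[C@H](C)[C@@H](O)c1cc(OC)c(OC)c(OC)c1 | intermediate
3 | (1R,2S)-2-methyl-1-(3,4,5-trimethoxyphenyl)butane-1,4-diol | OCC[C@H](C)[C@@H](O)c1cc(OC)c(OC)c(OC)c1 | intermediate
4 | (4S,5R)-4-methyl-5-(3,4,5-trimethoxyphenyl)oxolan-2-one | O=C1C[C@H](C)[C@H](c2cc(OC)c(OC)c(OC)c2)O1 | intermediate
5 | rac-2-vinyloxirane | C=CC1CO1 | starting material
6 | (S)-2-methoxybut-3-en-1-ol | OC[C@@H](OC)C=C | intermediate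
7 | (S)-2-methoxybut-3-en-1-yl trifluoromethanesulfonate | FC(F)(F)S(=O)(=O)OC[C@@H](OC)C=C | intermediate
8 | (3S,4S,5R)-3-[(2R)-2-methoxybut-3-en-1-yl]-4-methyl-5-(3,4,5-trimethoxyphenyl)oxolan-2-one | O=C1[C@@H](C[C@@H](OC)C=C)[C@H](C)[C@H](c2cc(OC)c(OC)c(OC)c2)O1 | intermediate
9 | (2R,3S,4S)-4-[(2R)-2-methoxybut-3-en-1-yl]-3-methyl-5-methylidene-2-(3,4,5-trimethoxyphenyl)oxolane | C=C1[C@@H](C[C@@H](OC)C=C)[C@H](C)[C@H](c2cc(OC)c(OC)c(OC)c2)O1 | intermediate
10 | (2R,3S,3aS,5R)-5-methoxy-3-methyl-2-(3,4,5-trimethoxyphenyl)-3,3a,4,5-tetrahydro-2H-cyclopenta[b]furan | C1=C2O[C@@H](c3cc(OC)c(OC)c(OC)c3)[C@@H](C)[C@@H]2C[C@H]1OC | intermediate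
11 | endo-chlorocyclopropane: CHCl added across the enol ether double bond of 10 on the face of the methoxy group, chlorine over the five-membered carbocycle | Cl[C@@H]1[C@@H]2[C@H](OC)C[C@H]3[C@H](C)[C@H](c4cc(OC)c(OC)c(OC)c4)O[C@@]123 | intermediate
12 | (2R,3S,3aS,5R)-5-methoxy-3-methyl-2-(3,4,5-trimethoxyphenyl)-3,3a,4,5-tetrahydro-2H-1-benzofuran-1-ium chloride | CO[C@H]1C=CC2=[O+][C@@H](c3cc(OC)c(OC)c(OC)c3)[C@@H](C)[C@@H]2C1.[Cl-] | intermediate
13 | (4R,6S)-6-[(1R,2S)-1-hydroxy-1-(3,4,5-trimethoxyphenyl)propan-2-yl]-4-methoxycyclohex-2-en-1-one | O=C1C=C[C@H](OC)C[C@H]1[C@H](C)[C@@H](O)c2cc(OC)c(OC)c(OC)c2 | intermediate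
14 | megaphone | C=CC[C@]1([C@H](C)[C@@H](O)c2cc(OC)c(OC)c(OC)c2)C[C@@H](OC)C=CC1=O | target

**Count.** Total: 10 steps. Longest linear sequence: 8 steps (steps 1, 2, 3, 6, 7, 8, 9, 10).

**Steps most likely to fail**

Step 9. The carbenoid may place the chlorine exo, an isomer that cannot open to a cis-cycloalkenyl cation, and the oxocarbenium ion may lose its γ-proton instead of taking up water. The fallback sets out from 10 and comes back at 13. Mild aqueous acid hydrolysis of 10 gives the hydroxy ketone (2S,4R)-2-[(1R,2S)-1-hydroxy-1-(3,4,5-trimethoxyphenyl)propan-2-yl]-4-methoxycyclopentan-1-one F1. LDA with TMSCl as internal quench silylates the alcohol and the less substituted enolate to give the bis(trimethylsilyl) compound F2. Simmons–Smith cyclopropanation (Et2Zn, CH2I2) of the silyl enol ether gives the siloxycyclopropane F3. FeCl3 in DMF opens the ring-fusion bond by a radical pathway (Ito–Saegusa ring expansion) to the β-chloro ketone F4, and NaOAc in MeOH eliminates HCl to give 13.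

Step 10. Deprotonation of the tertiary C6–H beside a lithium alkoxide may be slow or go to the γ-position, and facial selectivity of the allylation may be poor. The fallback sets out from 13 and comes back at 14. TESCl and imidazole give the triethylsilyl ether F5. KN(SiMe3)2 and allyl chloroformate give the allyl dienol carbonate F6. Pd2(dba)3 with a t-Bu-PHOX ligand (the antipode that reinforces the substrate bias) effects a decarboxylative Tsuji allylation under catalyst control to megaphone triethylsilyl ether F7, and TBAF gives 14.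

Step 8. The ruthenium carbene may be trapped by the enol ether as a Fischer carbene, the exocyclic double bond of 9 may migrate into the oxolane ring before closure, and the strained ring-fusion alkene may form slowly. The fallback sets out from 8 and comes back at 10. Lactone 8 is treated directly with the reduced titanium ethylidene reagent of the Takai–Utimoto type (TiCl4, TMEDA, Zn, PbCl2, CH3CHBr2); a titanium alkylidene formed at the terminal alkene olefinates the lactone carbonyl intramolecularly, so neither 9 nor a ruthenium catalyst is needed and no new compound is made (F0).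

**Further compounds**
F1 | step 9 | (2S,4R)-2-[(1R,2S)-1-hydroxy-1-(3,4,5-trimethoxyphenyl)propan-2-yl]-4-methoxycyclopentan-1-one | O=C1C[C@H](OC)C[C@H]1[C@H](C)[C@@H](O)c2cc(OC)c(OC)c(OC)c2
F2 | step 9 | trimethyl{[(3R,5S)-3-methoxy-5-[(1R,2S)-1-(3,4,5-trimethoxyphenyl)-1-(trimethylsilyloxy)propan-2-yl]cyclopent-1-en-1-yl]oxy}silane | C[Si](C)(C)OC1=C[C@H](OC)C[C@H]1[C@H](C)[C@@H](O[Si](C)(C)C)c2cc(OC)c(OC)c(OC)c2
F3 | step 9 | 1-(trimethylsilyloxy)bicyclo[3.1.0]hexane from F2, cyclopropane cis to the 4-methoxy group, 2-substituent and silyl ether as in F2 | C[Si](C)(C)O[C@@]12C[C@@H]1[C@H](OC)C[C@H]2[C@H](C)[C@@H](O[Si](C)(C)C)c3cc(OC)c(OC)c(OC)c3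
F4 | step 9 | (3R,4R,6S)-3-chloro-6-[(1R,2S)-1-hydroxy-1-(3,4,5-trimethoxyphenyl)propan-2-yl]-4-methoxycyclohexan-1-one | O=C1C[C@@H](Cl)[C@H](OC)C[C@H]1[C@H](C)[C@@H](O)c2cc(OC)c(OC)c(OC)c2
F5 | step 10 | (4R,6S)-4-methoxy-6-[(1R,2S)-1-(triethylsilyloxy)-1-(3,4,5-trimethoxyphenyl)propan-2-yl]cyclohex-2-en-1-one | O=C1C=C[C@H](OC)C[C@H]1[C@H](C)[C@@H](O[Si](CC)(CC)CC)c2cc(OC)c(OC)c(OC)c2
F6 | step 10 | prop-2-en-1-yl (4R)-4-methoxy-2-[(1R,2S)-1-(triethylsilyloxy)-1-(3,4,5-trimethoxyphenyl)propan-2-yl]cyclohexa-1,5-dien-1-yl carbonate | C=CCOC(=O)OC1=C([C@H](C)[C@@H](O[Si](CC)(CC)CC)c2cc(OC)c(OC)c(OC)c2)C[C@@H](OC)C=C1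
F7 | step 10 | (4R,6R)-4-methoxy-6-(prop-2-en-1-yl)-6-[(1R,2S)-1-(triethylsilyloxy)-1-(3,4,5-trimethoxyphenyl)propan-2-yl]cyclohex-2-en-1-one | C=CC[C@]1([C@H](C)[C@@H](O[Si](CC)(CC)CC)c2cc(OC)c(OC)c(OC)c2)C[C@@H](OC)C=CC1=O
F0 | step 8 | none | none
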